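**Plan**

1. Locants follow germacrane numbering: C1 furanone C–O carbon (bears C10), C2 furanone CH, C3 ketone, C4 C(Me)–O, C5=C6 enol‑lactone alkene, C7/C11/C12 butenolide, C13 its CH2OH, C8 acyloxy CH, C9 CH2, C10 CHMe. Retrosynthesis: remove the O8 acrylate, trace the C5=C6/butenolide unit back to a furan, then cut C2–C3 and O4–C1 together, which opens the furanone and the ten‑membered ring at once.
2. Enabling feature: O8 can be tied to the C3 carboxyl as a seven‑membered lactone across the furan C6–C7 bond, and the acetyl carbon C2 hangs from C8 through C9–C10–C1. Its enolate reaches C3 through a seven‑membered transition state, the lactone is ring‑expanded to the carbocycle, and the C4 hydroxyl then closes the furanone on C1.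
3. Forward ring order: furan (bought) → γ‑lactone O8–C1 (allylation, hydrogenation) → opened by MeLi to the methyl ketone → seven‑membered lactone O8–C3 → ten‑membered carbocycle plus furanone (key step) → butenolide by singlet‑oxygen oxidation of the furan → C5=C6 by dehydration.
4. Stereochemistry: C4 from methyl (S)‑2‑methylglycidate; C8 by ligand‑controlled iridium allylation; C10 by hydrogenation cis to the C8 furyl group; C5=C6 geometry enforced by the ring.
5. Helpers and their removal: the furan masks the butenolide; the seven‑membered lactone is tether, acyl donor and leaving group in one and ends as the free O8–H that takes the side chain; the O4 trimethylsilyl ether falls off in the acid half of the key step.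

Key step: step 10

Remark: 1, 3 and 6 are taken as catalogue compounds; the ligand in step 4 is written as (S)‑SEGPHOS on the assumption that it gives the 8S carbinol (otherwise the R ligand is used).

**Route**

Step 1
Reactants: 1 furan‑3,4‑diyldimethanol
Product: 2 mono‑TBDPS ether
Conditions: NaH (1.0 equiv), THF, 0 °C; TBDPSCl (1.0 equiv), 0 °C → rt
Reagents that add atoms: tert‑butyl(chloro)diphenylsilane, CC(C)(C)[Si](Cl)(c1ccccc1)c1ccccc1
Why: Statistical monosilylation of the symmetrical diol through its monosodium alkoxide (Williamson‑type O‑silylation) should give the mono ether, whose bulky non‑coordinating silyl group leaves the free CH2OH as the only directing group on the furan.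

Step 2
Reactants: 2 mono‑TBDPS ether; 3 methyl (2S)‑2‑methyloxirane‑2‑carboxylate
Product: 5 furyl α‑hydroxy ester, via dilithiated furan 4 (not isolated)
Conditions: n‑BuLi (2.2 equiv), THF, −78 → 0 °C; MgBr2·OEt2 (1.1 equiv), −40 °C; CuI (10 mol%), 3, −40 → 0 °C; aq NH4Cl
Reagents that add atoms: none
Why: Alkoxide‑directed ortho‑lithiation of the 3‑furylmethanol at the adjacent α‑position, transmetalation and copper‑catalysed Grignard opening of the glycidic ester at its unsubstituted CH2 (SN2) should form the C5–C6 bond, the quaternary C4 centre being taken unchanged from 3 because its C–O bond is not broken.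

Step 3
Reactants: 6 ethyl 2‑(hydroxymethyl)prop‑2‑enoate
Product: 7 allylic tert‑butyl carbonate
Conditions: Boc2O, DMAP (cat.), CH2Cl2, 0 °C → rt
Reagents that add atoms: di‑tert‑butyl dicarbonate, CC(C)(C)OC(=O)OC(=O)OC(C)(C)C
Why: DMAP‑catalysed O‑acylation of the Morita–Baylis–Hillman alcohol gives the allylic carbonate that serves as the allyl donor.

Step 4
Reactants: 5 furyl α‑hydroxy ester; 7 allylic tert‑butyl carbonate
Product: 9 α‑methylene γ‑lactone, via homoallylic alcohol 8 (not isolated)
Conditions: [Ir(cod)Cl]2 (2.5 mol%), (S)‑SEGPHOS (5 mol%), 4‑cyano‑3‑nitrobenzoic acid (10 mol%), Cs2CO3 (20 mol%), THF, 70 °C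
Reagents that add atoms: none
Why: Krische‑type iridium‑catalysed transfer‑hydrogenative 2‑(alkoxycarbonyl)allylation: the primary alcohol is dehydrogenated in situ, the aldehyde is allylated by the chiral π‑allyliridium C,O‑benzoate and the alkoxide lactonises onto the ethyl ester, C8 being set by the ligand (8S) while the tertiary alcohol and methyl ester stay untouched.

Step 5
Reactants: 9 α‑methylene γ‑lactone
Product: 10 cis γ‑lactone methyl ester
Conditions: H2 (1 atm), RhCl(PPh3)3 (5 mol%), benzene/EtOH, rt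
Reagents that add atoms: none
Why: Homogeneous hydrogenation of the exocyclic 1,1‑disubstituted alkene (Wilkinson‑type) should add hydrogen from the lactone face opposite the furyl group at C8 and so set C10 cis to it (10S), without reducing the furan or cleaving the furfuryl‑type C–O bond.

Step 6
Reactants: 10 cis γ‑lactone methyl ester
Product: 12 γ‑lactone carboxylic acid, via ring‑opened diacid 11 (not isolated)
Conditions: LiOH·H2O (4 equiv), THF/H2O, 0 °C → rt; then 1 M HCl to pH 2, rt
Reagents that add atoms: lithium hydroxide, [Li+].[OH-]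
Why: Saponification cleaves the methyl ester and opens the γ‑lactone (C10 is then α to a carboxylate and not epimerisable), and on acidification only the γ‑hydroxy acid recloses (5‑exo‑trig lactonisation), which leaves the C3 carboxylic acid free.

Step 7
Reactants: 12 γ‑lactone carboxylic acid
Product: 13 hydroxy keto acid
Conditions: MeLi (3.2 equiv), THF, −78 °C; AcOH, −78 °C
Reagents that add atoms: methyllithium, [Li]C
Why: Monoaddition of MeLi to the γ‑lactone through a lithium hemiketalate that persists at −78 °C should give the γ‑hydroxy methyl ketone after a cold quench, the lithium carboxylate and alkoxide formed first being inert at this temperature (lactone‑to‑methyl‑ketone opening).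

Step 8
Reactants: 13 hydroxy keto acid
Product: 14 seven‑membered lactone
Conditions: 2‑methyl‑6‑nitrobenzoic anhydride (1.3 equiv), DMAP, Et3N, CH2Cl2 (2 mM, slow addition), rt
Reagents that add atoms: none
Why: Shiina lactonisation should close the seven‑membered lactone between the C3 acid and the secondary C8 hydroxyl, the furan 2,3‑bond holding both arms cis and the tertiary C4 hydroxyl being unable to lactonise.

Step 9
Reactants: 14 seven‑membered lactone
Product: 15 O4‑trimethylsilyl ether
Conditions: 1‑(trimethylsilyl)imidazole, CH2Cl2, rt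
Reagents that add atoms: 1‑(trimethylsilyl)imidazole, C[Si](C)(C)n1ccnc1
Why: Neutral O‑silylation of the tertiary alcohol avoids enolisation of the ketone, removes the only acidic O–H and turns the lactone into an α‑silyloxy ester, a better acyl donor.

Step 10
Reactants: 15 O4‑trimethylsilyl ether
Product: 17 macrocyclic furanone alcohol, via macrocyclic diketone 16 (not isolated)
Conditions: LiN(SiMe3)2 (1.2 equiv), THF (10 mM), −78 → −20 °C; then TsOH·H2O (3 equiv), THF/H2O, 0 °C → rt
Reagents that add atoms: none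
Why: Proposed new method: kinetic deprotonation of the acetyl CH3 (C2) gives a lithium enolate that adds to the lactone carbonyl C3 through a seven‑membered chelated transition state, and the bridged lithium hemiketalate (11‑oxabicyclo[4.4.1] core) collapses by cleavage of the C3–O8 bond, so that the seven‑membered lactone is ring‑expanded to the ten‑membered carbocycle (O→C acyl transfer) and the released alkoxide is quenched by the new 1,3‑diketone, whose enolate makes the transfer irreversible. The closest known reactions are the intramolecular Claisen (Dieckmann‑type) acylation of ketone enolates by esters and lactones and acyl‑transfer ring expansions of lactones, which have not been used to reach a ten‑membered carbocycle from a tethered methyl ketone; the acid half is the classical cyclodehydration of α'‑hydroxy‑1,3‑diketones to 3(2H)‑furanones. Ring closures: the carbocycle forms by 7‑exo‑trig attack of C2 on C3 followed by ring expansion, and the furanone by 5‑exo‑trig addition of the liberated C4 hydroxyl to the C1 carbonyl and loss of water. No stereocentre is created; C4, C8 and C10 are carried through, C10 being protected first by regioselective enolisation at the methyl group (hindered base, −78 °C) and then by the diketonate. The step needs C‑acylation at C3 only and furanone closure by O4 and not by O8: at the furan stage the substrate offers no other electrophile and no other acidic C–H, and under the reversible aqueous acid conditions the cyclically conjugated 3(2H)‑furanone is the expected sink over the exocyclic enol ether that O8 would give.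

Step 11
Reactants: 6 ethyl 2‑(hydroxymethyl)prop‑2‑enoate
Product: 18 TBS ether ethyl ester
Conditions: TBSCl, imidazole, DMF, 0 °C → rt
Reagents that add atoms: tert‑butyl(chloro)dimethylsilane, CC(C)(C)[Si](C)(C)Cl
Why: Imidazole‑promoted O‑silylation of the primary allylic alcohol is routine.

Step 12
Reactants: 18 TBS ether ethyl ester
Product: 19 silyloxymethyl acrylic acid
Conditions: LiOH·H2O, THF/H2O, 0 °C; then 1 M HCl to pH 4, 0 °C
Reagents that add atoms: lithium hydroxide, [Li+].[OH-]
Why: Saponification of the ethyl ester at 0 °C followed by mild acidification should give the acid with the silyl ether intact.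

Step 13
Reactants: 17 macrocyclic furanone alcohol; 19 silyloxymethyl acrylic acid
Product: 20 O8 acrylate ester
Conditions: 2,4,6‑trichlorobenzoyl chloride, Et3N, THF, rt; then 17, DMAP, toluene, rt
Reagents that add atoms: none
Why: Yamaguchi esterification through the mixed 2,4,6‑trichlorobenzoic anhydride should acylate the hindered secondary C8 hydroxyl without conjugate addition to the acrylate.

Step 14
Reactants: 20 O8 acrylate ester
Product: 22 γ‑hydroxybutenolide, via endoperoxide 21 (not isolated)
Conditions: O2, visible light, tetraphenylporphyrin (cat.), i‑Pr2NEt, CH2Cl2, −78 °C → rt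
Reagents that add atoms: dioxygen, O=O
Why: [4+2] cycloaddition of singlet oxygen to the electron‑rich furan followed by base‑induced Kornblum–DeLaMare fragmentation of the endoperoxide at its only C–H (C12) should give the γ‑hydroxybutenolide with the carbonyl at C12 and the hemiketal at C6, the electron‑poor furanone and acrylate being inert to singlet oxygen.

Step 15
Reactants: 22 γ‑hydroxybutenolide
Product: 24 bis‑silyl ether of the target, via hemiketal mesylate 23 (not isolated)
Conditions: MsCl, Et3N, CH2Cl2, −20 °C → rt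
Reagents that add atoms: none
Why: Sulfonylation of the hemiketal hydroxyl and loss of methanesulfonate together with a C5 proton (E1‑type dehydration of a γ‑hydroxybutenolide) should give the γ‑ylidenebutenolide, the ten‑membered ring allowing only the geometry with C4 and C7 cis on the new alkene (E).

Step 16
Reactants: 24 bis‑silyl ether of the target
Product: 25 CNP0261115.1
Conditions: HF·pyridine, pyridine, THF, 0 °C → rt
Reagents that add atoms: none
Why: Global desilylation with buffered HF should cleave both silyl ethers under conditions that the enol lactone, furanone and acrylate ester tolerate.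

**Compound list**

1 | furan‑3,4‑diyldimethanol | OCc1cocc1CO | starting material
2 | [4‑({[tert‑butyl(diphenyl)silyl]oxy}methyl)furan‑3‑yl]methanol | OCc1cocc1CO[Si](c1ccccc1)(c1ccccc1)C(C)(C)C | intermediate
3 | methyl (2S)‑2‑methyloxirane‑2‑carboxylate | COC(=O)[C@]1(C)CO1 | starting material
4 | dilithiated 2 (lithium alkoxide, lithium on the furan carbon next to the CH2OLi group; not isolated) | [Li]OCc1c([Li])occ1CO[Si](c1ccccc1)(c1ccccc1)C(C)(C)C | intermediate
5 | methyl (2S)‑3‑[4‑({[tert‑butyl(diphenyl)silyl]oxy}methyl)‑3‑(hydroxymethyl)furan‑2‑yl]‑2‑hydroxy‑2‑methylpropanoate | COC(=O)[C@@](C)(O)Cc1occ(CO[Si](c2ccccc2)(c2ccccc2)C(C)(C)C)c1CO | intermediate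
6 | ethyl 2‑(hydroxymethyl)prop‑2‑enoate | C=C(CO)C(=O)OCC | starting material
7 | ethyl 2‑{[(tert‑butoxycarbonyl)oxy]methyl}prop‑2‑enoate | C=C(COC(=O)OC(C)(C)C)C(=O)OCC | intermediate
8 | ethyl (4S)‑4‑hydroxy‑2‑methylidene‑4‑{4‑(TBDPS‑oxymethyl)‑2‑[(2S)‑2‑hydroxy‑3‑methoxy‑2‑methyl‑3‑oxopropyl]furan‑3‑yl}butanoate (not isolated) | CCOC(=O)C(=C)C[C@H](O)c1c(C[C@](C)(O)C(=O)OC)occ1CO[Si](c2ccccc2)(c2ccccc2)C(C)(C)C | intermediate
9 | methyl (2S)‑2‑hydroxy‑2‑methyl‑3‑{3‑[(2S)‑4‑methylidene‑5‑oxooxolan‑2‑yl]‑4‑(TBDPS‑oxymethyl)furan‑2‑yl}propanoate | C=C1C[C@@H](c2c(C[C@](C)(O)C(=O)OC)occ2CO[Si](c3ccccc3)(c3ccccc3)C(C)(C)C)OC1=O | intermediate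
10 | methyl (2S)‑2‑hydroxy‑2‑methyl‑3‑{3‑[(2S,4S)‑4‑methyl‑5‑oxooxolan‑2‑yl]‑4‑(TBDPS‑oxymethyl)furan‑2‑yl}propanoate | C[C@H]1C[C@@H](c2c(C[C@](C)(O)C(=O)OC)occ2CO[Si](c3ccccc3)(c3ccccc3)C(C)(C)C)OC1=O | intermediate
11 | (2S,4S)‑4‑{2‑[(2S)‑2‑carboxy‑2‑hydroxypropyl]‑4‑(TBDPS‑oxymethyl)furan‑3‑yl}‑4‑hydroxy‑2‑methylbutanoic acid (not isolated) | OC(=O)[C@@H](C)C[C@H](O)c1c(C[C@](C)(O)C(=O)O)occ1CO[Si](c2ccccc2)(c2ccccc2)C(C)(C)C | intermediate
12 | (2S)‑2‑hydroxy‑2‑methyl‑3‑{3‑[(2S,4S)‑4‑methyl‑5‑oxooxolan‑2‑yl]‑4‑(TBDPS‑oxymethyl)furan‑2‑yl}propanoic acid | C[C@H]1C[C@@H](c2c(C[C@](C)(O)C(=O)O)occ2CO[Si](c3ccccc3)(c3ccccc3)C(C)(C)C)OC1=O | intermediate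
13 | (2S)‑2‑hydroxy‑3‑{3‑[(1S,3S)‑1‑hydroxy‑3‑methyl‑4‑oxopentyl]‑4‑(TBDPS‑oxymethyl)furan‑2‑yl}‑2‑methylpropanoic acid (may equilibrate with its five‑membered lactol) | CC(=O)[C@@H](C)C[C@H](O)c1c(C[C@](C)(O)C(=O)O)occ1CO[Si](c2ccccc2)(c2ccccc2)C(C)(C)C | intermediate
14 | furan‑fused seven‑membered lactone: ring O8–C3(=O)–C4(CH3)(OH)–C5H2–C6(furan C‑2)=C7(furan C‑3)–C8H; C8 bears the (2S)‑2‑methyl‑3‑oxobutyl chain, furan C‑4 the CH2OTBDPS group; 4S,8S,10S | CC(=O)[C@@H](C)C[C@@H]1OC(=O)[C@@](C)(O)Cc2occ(CO[Si](c3ccccc3)(c3ccccc3)C(C)(C)C)c12 | intermediate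
15 | O4‑trimethylsilyl ether of 14 | CC(=O)[C@@H](C)C[C@@H]1OC(=O)[C@@](C)(O[Si](C)(C)C)Cc2occ(CO[Si](c3ccccc3)(c3ccccc3)C(C)(C)C)c12 | intermediate
16 | ten‑membered carbocyclic 1,3‑diketone (C1 and C3 ketones, C2H2 between them) fused at C6–C7 to the furan, free 8‑OH, 4‑OSiMe3; 4S,8S,10S (not isolated) | C[C@H]1C[C@H](O)c2c(C[C@](C)(O[Si](C)(C)C)C(=O)CC1=O)occ2CO[Si](c3ccccc3)(c3ccccc3)C(C)(C)C | intermediate
17 | macrocyclic 3(2H)‑furanone alcohol: ten‑membered carbocycle bridged C1–O–C4 (C1=C2–C3=O), fused at C6–C7 to the 4‑(TBDPS‑oxymethyl)furan, free 8‑OH; 4S,8S,10S | O[C@H]1C[C@H](C)C2=CC(=O)[C@](C)(Cc3occ(CO[Si](c4ccccc4)(c4ccccc4)C(C)(C)C)c31)O2 | intermediate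
18 | ethyl 2‑({[tert‑butyl(dimethyl)silyl]oxy}methyl)prop‑2‑enoate | C=C(CO[Si](C)(C)C(C)(C)C)C(=O)OCC | intermediate
19 | 2‑({[tert‑butyl(dimethyl)silyl]oxy}methyl)prop‑2‑enoic acid | C=C(CO[Si](C)(C)C(C)(C)C)C(=O)O | intermediate
20 | 8‑O‑[2‑(TBS‑oxymethyl)acryloyl] ester of 17 | C=C(CO[Si](C)(C)C(C)(C)C)C(=O)O[C@H]1C[C@H](C)C2=CC(=O)[C@](C)(Cc3occ(CO[Si](c4ccccc4)(c4ccccc4)C(C)(C)C)c31)O2 | intermediate
21 | 2,5‑endoperoxide of the furan ring of 20 (O–O bridge between C6 and C12; not isolated) | C=C(CO[Si](C)(C)C(C)(C)C)C(=O)O[C@H]1C[C@H](C)C2=CC(=O)[C@](C)(CC34OOC(O3)C(CO[Si](c5ccccc5)(c5ccccc5)C(C)(C)C)=C41)O2 | intermediate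
22 | γ‑hydroxybutenolide: C12 lactone carbonyl, C6 hemiketal OH (epimer mixture), C5H2, C7=C11 | C=C(CO[Si](C)(C)C(C)(C)C)C(=O)O[C@H]1C[C@H](C)C2=CC(=O)[C@](C)(CC3(O)OC(=O)C(CO[Si](c4ccccc4)(c4ccccc4)C(C)(C)C)=C31)O2 | intermediate
23 | C6 methanesulfonate of 22 (not isolated) | C=C(CO[Si](C)(C)C(C)(C)C)C(=O)O[C@H]1C[C@H](C)C2=CC(=O)[C@](C)(CC3(OS(C)(=O)=O)OC(=O)C(CO[Si](c4ccccc4)(c4ccccc4)C(C)(C)C)=C31)O2 | intermediate
24 | bis‑silyl ether of the target (13‑O‑TBDPS, side‑chain O‑TBS) | C=C(CO[Si](C)(C)C(C)(C)C)C(=O)O[C@H]1C[C@H](C)C2=CC(=O)[C@](C)(/C=C3/OC(=O)C(CO[Si](c4ccccc4)(c4ccccc4)C(C)(C)C)=C31)O2 | intermediate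
25 | CNP0261115.1: (4S,8S,10S)‑13‑hydroxy‑8‑[2‑(hydroxymethyl)acryloyloxy]‑3‑oxo‑1,4‑epoxygermacra‑1,5E,7(11)‑trien‑12,6‑olide | C=C(CO)C(=O)O[C@H]1C[C@H](C)C2=CC(=O)[C@](C)(/C=C3/OC(=O)C(CO)=C31)O2 | target

**Totals**

Total step count: 16. Longest linear sequence: 13 steps (1, 2, 4–10, 13–16).

**Steps most likely to fail**

1. Step 10 (proposed new method). The bridged hemiketalate may collapse back to lactone and enolate instead of expanding the ring. Enolate equilibration would then erode C10, and in the acid half the vinylogous ester may close through O8 instead of O4. Fallback with known reactions, setting out from 13 and returning at 17: 13 is coupled with N,O‑dimethylhydroxylamine hydrochloride (EDC·HCl, HOBt, i‑Pr2NEt) to the Weinreb amide F1. Both hydroxyls are silylated (Et3SiOTf, 2,6‑lutidine, −78 °C) to the bis(triethylsilyl) ether F2. The kinetic lithium enolate of the methyl ketone (LiN(SiMe3)2, THF, high dilution, −78 → 0 °C) is acylated intramolecularly by the Weinreb amide, whose chelated tetrahedral intermediate cannot revert, giving the bis‑silyl macrocyclic 1,3‑diketone F3. TsOH·H2O in wet THF then removes both silyl groups and closes the furanone to 17.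

2. Step 2. Lithiation may occur at the other furan α‑position, or the aryl‑metal may add to the ester carbonyl instead of opening the epoxide. Fallback setting out from 2 and 3 and returning at 5, in which the tether and not the metalation fixes the site: 3 is saponified (KOH, MeOH, 0 °C) to potassium (2S)‑2‑methyloxirane‑2‑carboxylate F4. F4 is esterified with 2 (2,4,6‑trichlorobenzoyl chloride, Et3N, DMAP) to the glycidic ester F5. A Lewis acid (Et2AlCl or BF3·OEt2, CH2Cl2, −78 °C) triggers a furan‑terminated epoxide cyclisation (intramolecular Friedel–Crafts alkylation) in which only the neighbouring furan α‑carbon can reach the epoxide CH2, giving the seven‑membered hydroxy lactone F6. Methanolysis (K2CO3, MeOH) opens F6 to 5.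

3. Step 4. Dehydrogenation and allylation of the doubly ortho‑substituted furylmethanol may be slow, the hydroxy ester may lactonise under the basic conditions, or catalyst control at C8 may be poor. Fallback setting out from 5 and returning at 9, working at the aldehyde level: 5 is oxidised (MnO2, CH2Cl2) to the furan‑3‑carbaldehyde F7. F7 undergoes chromium‑catalysed enantioselective 2‑(alkoxycarbonyl)allylation with ethyl 2‑(bromomethyl)acrylate (CrCl2 10 mol%, chiral bis(oxazoline) ligand, Mn powder, THF) to give 8, which lactonises on mild acid work‑up to 9.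

**Further compounds**

F1 | step 10 | Weinreb amide of 13: (2S)‑2‑hydroxy‑3‑{3‑[(1S,3S)‑1‑hydroxy‑3‑methyl‑4‑oxopentyl]‑4‑(TBDPS‑oxymethyl)furan‑2‑yl}‑N‑methoxy‑N,2‑dimethylpropanamide | CC(=O)[C@@H](C)C[C@H](O)c1c(C[C@](C)(O)C(=O)N(C)OC)occ1CO[Si](c2ccccc2)(c2ccccc2)C(C)(C)C
F2 | step 10 | 4,8‑bis(triethylsilyl) ether of F1 | CC(=O)[C@@H](C)C[C@H](O[Si](CC)(CC)CC)c1c(C[C@](C)(O[Si](CC)(CC)CC)C(=O)N(C)OC)occ1CO[Si](c2ccccc2)(c2ccccc2)C(C)(C)C
F3 | step 10 | 4,8‑bis(triethylsilyl) ether of the macrocyclic 1,3‑diketone (the 8‑O‑silylated, triethylsilyl analogue of 16) | C[C@H]1C[C@H](O[Si](CC)(CC)CC)c2c(C[C@](C)(O[Si](CC)(CC)CC)C(=O)CC1=O)occ2CO[Si](c3ccccc3)(c3ccccc3)C(C)(C)C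
F4 | step 2 | potassium (2S)‑2‑methyloxirane‑2‑carboxylate | [K+].[O-]C(=O)[C@]1(C)CO1
F5 | step 2 | [4‑(TBDPS‑oxymethyl)furan‑3‑yl]methyl (2S)‑2‑methyloxirane‑2‑carboxylate | O=C(OCc1cocc1CO[Si](c2ccccc2)(c2ccccc2)C(C)(C)C)[C@]3(C)CO3
F6 | step 2 | furan‑fused seven‑membered hydroxy lactone with unsubstituted C8H2: ring O–C(=O)–C(CH3)(OH)–CH2–furan C‑2/C‑3–CH2, furan C‑4 bearing CH2OTBDPS; S at the carbinol carbon | O=C1OCc2c(CO[Si](c3ccccc3)(c3ccccc3)C(C)(C)C)coc2C[C@]1(C)O
F7 | step 4 | methyl (2S)‑3‑[3‑formyl‑4‑(TBDPS‑oxymethyl)furan‑2‑yl]‑2‑hydroxy‑2‑methylpropanoate | COC(=O)[C@@](C)(O)Cc1occ(CO[Si](c2ccccc2)(c2ccccc2)C(C)(C)C)c1C=O
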